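**Plan**

1. Numbering used throughout: ring C1 (the CH stereocentre) to C14, with C2 the allylic CH2 of the (Z)-C3=C4 olefin; C8 carries CH2OH; side chain C15(Me)=C16–C17–C18=C19Me2.
2. Retrosynthetic cuts, in order: C16–C17 and C15–CH3 (alkyne carboalumination/prenylation); ring bond C1–C2 (enolate C-alkylation); C7=C8 (Wittig); C8–C9 (ylide alkylation); C10–C11 (alkenylalane plus ethylene oxide).
3. Enabling feature: C1 is flanked by the side-chain sp2 carbon C15 and by C2, a primary allylic carbon. With C15 temporarily an imide carbonyl, C1 is an enolate carbon and the C1–C2 bond closes the 14-membered carbocycle by SN2 on a neryl-type chloride.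
4. Forward order: nerol gives the C2–C7 chloro aldehyde; 5-hexyn-1-ol gives the C9–C15 iodo acid, then the camphorsultam imide, then the ylide; Wittig joins the chain; ring closure; reduction, alkyne formation and carboalumination/prenylation finish the side chain, with no protecting group after the ring closure.
5. Stereochemistry: C1 (R) from the (2S)-bornane-10,2-sultam during ring closure; (Z)-C3=C4 from nerol; C7=C8 from the (E)-selective stabilised Wittig; C11=C12 and C15=C16 from syn carboalumination.

Key step: step 11

Assumption: the chelated (Z)-enolate of an N-acyl (2R)-bornane-10,2-sultam is alkylated on its Cα-Re face, so the (2S)-auxiliary used here exposes the Cα-Si face, which for the C1 enolate corresponds to (R); both sultam enantiomers are commercial.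

**Route**

Step 1
Reactants: 1 nerol, (2Z)-3,7-dimethylocta-2,6-dien-1-ol
Product: 2 neryl chloride, (2Z)-1-chloro-3,7-dimethylocta-2,6-diene
Conditions: NCS, Me2S, CH2Cl2, −40 → 0 °C
Reagents that add atoms: N-chlorosuccinimide, ClN1C(=O)CCC1=O
Why: In this Corey–Kim chlorination chloride displaces the alkoxysulfonium ion at the primary carbon by SN2, so neither allylic transposition nor loss of the (Z)-geometry should occur.

Step 2
Reactants: 2 neryl chloride
Product: 3 racemic 3-[(3Z)-5-chloro-3-methylpent-3-en-1-yl]-2,2-dimethyloxirane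
Conditions: mCPBA, NaHCO3, CH2Cl2, 0 °C
Reagents that add atoms: 3-chloroperbenzoic acid, OOC(=O)c1cccc(Cl)c1
Why: In this Prilezhaev epoxidation the electrophilic peracid should choose the remote trisubstituted alkene because the allylic chlorine deactivates the other one; the epoxide stereocentre forms as a racemate and is excised in step 3.

Step 3
Reactants: 3 racemic chloro epoxide
Product: 4 (4Z)-6-chloro-4-methylhex-4-enal
Conditions: H5IO6, THF/Et2O, 0 °C
Reagents that add atoms: none
Why: Periodic acid opens the epoxide and cleaves the resulting glycol (Malaprade-type cleavage), releasing acetone and the aldehyde in a weakly nucleophilic ethereal medium that should spare the allylic chloride.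

Step 4
Reactants: 5 5-hexyn-1-ol
Product: 6 tert-butyl(hex-5-yn-1-yloxy)dimethylsilane
Conditions: TBSCl, imidazole, CH2Cl2, 23 °C
Reagents that add atoms: tert-butyldimethylsilyl chloride, CC(C)(C)[Si](C)(C)Cl
Why: Standard silyl ether protection masks the hydroxyl against AlMe3 and n-BuLi in step 5.

Step 5
Reactants: 6 tert-butyl(hex-5-yn-1-yloxy)dimethylsilane
Product: 8 (3E)-8-[(tert-butyldimethylsilyl)oxy]-4-methyloct-3-en-1-ol, via alkenyldimethylalane 7 (not isolated)
Conditions: AlMe3, Cp2ZrCl2 (cat.), CH2Cl2, 23 °C; then n-BuLi, THF/hexane, −78 °C; ethylene oxide, −78 → 0 °C; aqueous work-up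
Reagents that add atoms: trimethylaluminium, C[Al](C)C; ethylene oxide, C1CO1
Why: The Cp2ZrCl2-catalysed Negishi carboalumination adds methyl and aluminium syn across the terminal alkyne (methyl to the internal carbon), and the ate complex formed with n-BuLi opens ethylene oxide with retention, fixing the (E)-C11=C12 olefin.

Step 6
Reactants: 8 (3E)-8-[(tert-butyldimethylsilyl)oxy]-4-methyloct-3-en-1-ol
Product: 9 tert-butyl{[(5E)-8-iodo-5-methyloct-5-en-1-yl]oxy}dimethylsilane
Conditions: iodine, PPh3, imidazole, CH2Cl2, 0 → 23 °C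
Reagents that add atoms: iodine, [I][I]
Why: In this Garegg–Samuelsson (Appel-type) iodination iodide displaces the alkoxyphosphonium ion at the primary carbon without touching the olefin geometry.

Step 7
Reactants: 9 silyl ether iodide
Product: 10 (5E)-8-iodo-5-methyloct-5-enoic acid
Conditions: CrO3, H2SO4, H2O, acetone, 0 °C
Reagents that add atoms: water, O
Why: Under Jones oxidation conditions the acid cleaves the primary silyl ether and the liberated alcohol is oxidised through the aldehyde hydrate to the acid, while the alkyl iodide and the trisubstituted alkene should be inert at 0 °C.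

Step 8
Reactants: 10 (5E)-8-iodo-5-methyloct-5-enoic acid; 11 (2S)-bornane-10,2-sultam [(1R)-(+)-2,10-camphorsultam]
Product: 13 N-[(5E)-8-iodo-5-methyloct-5-enoyl]-(2S)-bornane-10,2-sultam, via acid chloride 12 (not isolated)
Conditions: (COCl)2, DMF (cat.), CH2Cl2, 0 → 23 °C; then 11, Et3N, DMAP (cat.), CH2Cl2, 0 → 23 °C
Reagents that add atoms: none
Why: N-acylation of the sulfonamide nitrogen by the acid chloride (DMAP-catalysed acyl transfer) is fast compared with any N-alkylation by the primary iodide and leaves the auxiliary stereocentres untouched.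

Step 9
Reactants: 13 iodo imide; 14 methyl (triphenyl-λ5-phosphanylidene)acetate
Product: 15 methyl (5E)-6-methyl-10-oxo-10-[(2S)-bornane-10,2-sultam-N-yl]-2-(triphenyl-λ5-phosphanylidene)dec-5-enoate
Conditions: 14 (2.1 equiv), MeCN, 80 °C
Reagents that add atoms: none
Why: C-alkylation of the ester-stabilised ylide by the primary iodide followed by transylidation (the second equivalent of 14 acts as base) gives the α-substituted ylide under neutral conditions that should leave the base-sensitive imide alone.

Step 10
Reactants: 15 α-substituted ylide; 4 (4Z)-6-chloro-4-methylhex-4-enal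
Product: 16 methyl (2E,6Z)-8-chloro-6-methyl-2-{(3E)-4-methyl-8-oxo-8-[(2S)-bornane-10,2-sultam-N-yl]oct-3-en-1-yl}octa-2,6-dienoate
Conditions: 4 (1.3 equiv), CH2Cl2, 40 °C
Reagents that add atoms: none
Why: The Wittig reaction of an α-substituted ester-stabilised ylide is thermodynamically controlled and should give the (E)-enoate (ester trans to the aldehyde-derived chain, so C6 and C9 cis as the target requires), and its neutral conditions tolerate the allylic chloride and the imide.

Step 11
Reactants: 16 open-chain chloro enoate imide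
Product: 18 methyl (1E,5Z,8R,11E)-5,11-dimethyl-8-{[(2S)-bornane-10,2-sultam-N-yl]carbonyl}cyclotetradeca-1,5,11-triene-1-carboxylate, via sodium enolate 17 (not isolated)
Conditions: NaN(SiMe3)2 (1.05 equiv), THF (0.002 M), −78 °C; then HMPA, −78 → 23 °C
Reagents that add atoms: none
Why: Proposed new method: NaN(SiMe3)2 removes only the imide α-hydrogen of 16, which is several pKa units more acidic than the γ-hydrogens of the trisubstituted enoate, to give the sulfonyl-chelated (Z)-enolate 17, whose C1 displaces chloride from the primary allylic carbon C2 in an intramolecular SN2 C-alkylation. The closest known reaction types are the intermolecular alkylation of camphorsultam imide enolates by allylic halides and the macrocyclic C-alkylation of sulfone-, cyanohydrin- or keto ester-stabilised carbanions by allylic halides used for 14-membered terpenoid rings; an auxiliary-controlled macrocyclic enolate alkylation has no direct precedent. The 14-membered carbocycle closes in the 14-exo-tet mode, the chain being pre-folded by the cis arrangement of the ring carbons about C3=C4 and C7=C8. The new stereocentre C1 is controlled by the (2S)-sultam: the Cα-Si face of 17, remote from the chelated sodium and its sulfonyl oxygen, is open, and since the electrophile is tied to C1 only through a long flexible tether the auxiliary alone should decide the face, giving (R). The step needs cyclisation over oligomerisation, secured by high dilution and a single equivalent of base, and SN2 over SN2′ with retention of the (Z)-C3=C4 geometry, secured by the unhindered primary chloride and by the absence of Pd(PPh3)4-type catalysts or iodide that would equilibrate the allyl unit. The hindered α,β-disubstituted enoate is a poor Michael acceptor, so conjugate closure should not compete.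

Step 12
Reactants: 18 macrocyclic ester imide
Product: 19 (1R,3Z,7E,11E)-8-(hydroxymethyl)-4,12-dimethylcyclotetradeca-3,7,11-triene-1-carbaldehyde
Conditions: i-Bu2AlH (4 equiv), CH2Cl2, −78 °C; aqueous KNaC4H4O6 work-up
Reagents that add atoms: none
Why: In this hydride reduction the N-acyl sulfonamide should stop at a tetrahedral aluminium hemiaminal that is stable at −78 °C and releases the aldehyde only on work-up, while the enoate takes two hydrides in 1,2-fashion to the allylic alcohol; the C1 stereocentre is not involved.

Step 13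
Reactants: 19 hydroxy aldehyde
Product: 20 [(1E,5Z,8R,11E)-8-ethynyl-5,11-dimethylcyclotetradeca-1,5,11-trien-1-yl]methanol
Conditions: dimethyl (1-diazo-2-oxopropyl)phosphonate, K2CO3, MeOH, 0 → 23 °C
Reagents that add atoms: dimethyl (1-diazo-2-oxopropyl)phosphonate, COP(=O)(OC)C(=[N+]=[N-])C(C)=O
Why: The Ohira–Bestmann variant of the Seyferth–Gilbert homologation converts the aldehyde into the terminal alkyne through the diazoalkene and a carbene 1,2-hydrogen shift, under mildly basic conditions that should not epimerise the non-conjugated α-stereocentre.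

Step 14
Reactants: 20 ethynyl macrocycle; 21 1-chloro-3-methylbut-2-ene (prenyl chloride)
Product: 23 [(1E,5Z,8R,11E)-5,11-dimethyl-8-[(2E)-6-methylhepta-2,5-dien-2-yl]cyclotetradeca-1,5,11-trien-1-yl]methanol (target), via alkenyldimethylalane 22 (not isolated)
Conditions: AlMe3 (4 equiv), Cp2ZrCl2 (0.5 equiv), CH2Cl2, 23 °C; then 21, Pd(PPh3)4 (5 mol %), THF, 23 °C; aqueous work-up
Reagents that add atoms: trimethylaluminium, C[Al](C)C
Why: Negishi carboalumination (syn addition, methyl to the internal carbon) followed by Pd(PPh3)4-catalysed coupling of the alkenylalane with the primary terminus of the allylic chloride, with retention of alkene geometry, should give the (E)-trisubstituted 1,4-diene, the hydroxyl being carried as its dimethylaluminium alkoxide.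

**Compound list**

1 | nerol, (2Z)-3,7-dimethylocta-2,6-dien-1-ol | OC/C=C(/C)CCC=C(C)C | starting material
2 | neryl chloride, (2Z)-1-chloro-3,7-dimethylocta-2,6-diene | ClC/C=C(/C)CCC=C(C)C | intermediate
3 | racemic 3-[(3Z)-5-chloro-3-methylpent-3-en-1-yl]-2,2-dimethyloxirane | ClC/C=C(/C)CCC1OC1(C)C | intermediate
4 | (4Z)-6-chloro-4-methylhex-4-enal | ClC/C=C(/C)CCC=O | intermediate
5 | 5-hexyn-1-ol | C#CCCCCO | starting material
6 | tert-butyl(hex-5-yn-1-yloxy)dimethylsilane | C#CCCCCO[Si](C)(C)C(C)(C)C | intermediate
7 | (E)-alkenyldimethylalane from 6 (AlMe2 on the terminal carbon, cis to the new methyl; not isolated) | C[Al](C)/C=C(\C)CCCCO[Si](C)(C)C(C)(C)C | intermediate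
8 | (3E)-8-[(tert-butyldimethylsilyl)oxy]-4-methyloct-3-en-1-ol | OCC/C=C(\C)CCCCO[Si](C)(C)C(C)(C)C | intermediate
9 | tert-butyl{[(5E)-8-iodo-5-methyloct-5-en-1-yl]oxy}dimethylsilane | ICC/C=C(\C)CCCCO[Si](C)(C)C(C)(C)C | intermediate
10 | (5E)-8-iodo-5-methyloct-5-enoic acid | ICC/C=C(\C)CCCC(O)=O | intermediate
11 | (2S)-bornane-10,2-sultam, (1R)-(+)-2,10-camphorsultam | O=S1(=O)N[C@H]2C[C@@H]3CC[C@@]2(C1)C3(C)C | starting material
12 | (5E)-8-iodo-5-methyloct-5-enoyl chloride (not isolated) | ICC/C=C(\C)CCCC(Cl)=O | intermediate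
13 | N-[(5E)-8-iodo-5-methyloct-5-enoyl]-(2S)-bornane-10,2-sultam | ICC/C=C(\C)CCCC(=O)N1[C@H]2C[C@@H]3CC[C@@]2(CS1(=O)=O)C3(C)C | intermediate
14 | methyl (triphenyl-λ5-phosphanylidene)acetate | COC(=O)C=P(c1ccccc1)(c1ccccc1)c1ccccc1 | starting material
15 | methyl (5E)-6-methyl-10-oxo-10-[(2S)-bornane-10,2-sultam-N-yl]-2-(triphenyl-λ5-phosphanylidene)dec-5-enoate | COC(=O)C(CC/C=C(\C)CCCC(=O)N1[C@H]2C[C@@H]3CC[C@@]2(CS1(=O)=O)C3(C)C)=P(c1ccccc1)(c1ccccc1)c1ccccc1 | intermediate
16 | methyl (2E,6Z)-8-chloro-6-methyl-2-{(3E)-4-methyl-8-oxo-8-[(2S)-bornane-10,2-sultam-N-yl]oct-3-en-1-yl}octa-2,6-dienoate | ClC/C=C(/C)CC/C=C(/C(=O)OC)CC/C=C(\C)CCCC(=O)N1[C@H]2C[C@@H]3CC[C@@]2(CS1(=O)=O)C3(C)C | intermediate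
17 | sodium (Z)-enolate of 16 (enolate oxygen cis to the C14 chain; not isolated) | [Na+].[O-]/C(N1[C@H]2C[C@@H]3CC[C@@]2(CS1(=O)=O)C3(C)C)=C\CC/C(C)=C/CC/C(C(=O)OC)=C\CC/C(C)=C\CCl | intermediate
18 | methyl (1E,5Z,8R,11E)-5,11-dimethyl-8-{[(2S)-bornane-10,2-sultam-N-yl]carbonyl}cyclotetradeca-1,5,11-triene-1-carboxylate | O=C([C@H]4C/C=C(/C)CC/C=C(/C(=O)OC)CC/C=C(\C)CC4)N1[C@H]2C[C@@H]3CC[C@@]2(CS1(=O)=O)C3(C)C | intermediate
19 | (1R,3Z,7E,11E)-8-(hydroxymethyl)-4,12-dimethylcyclotetradeca-3,7,11-triene-1-carbaldehyde | O=C[C@H]1C/C=C(/C)CC/C=C(/CO)CC/C=C(\C)CC1 | intermediate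
20 | [(1E,5Z,8R,11E)-8-ethynyl-5,11-dimethylcyclotetradeca-1,5,11-trien-1-yl]methanol | C#C[C@H]1C/C=C(/C)CC/C=C(/CO)CC/C=C(\C)CC1 | intermediate
21 | 1-chloro-3-methylbut-2-ene (prenyl chloride) | CC(C)=CCCl | starting material
22 | (E)-alkenyldimethylalane from 20 (AlMe2 on C16, cis to the new C15 methyl; hydroxyl as its dimethylaluminium alkoxide; not isolated) | C[Al](C)/C=C(\C)[C@H]1C/C=C(/C)CC/C=C(/CO[Al](C)C)CC/C=C(\C)CC1 | intermediate
23 | [(1E,5Z,8R,11E)-5,11-dimethyl-8-[(2E)-6-methylhepta-2,5-dien-2-yl]cyclotetradeca-1,5,11-trien-1-yl]methanol | CC(C)=CC/C=C(\C)[C@H]1C/C=C(/C)CC/C=C(/CO)CC/C=C(\C)CC1 | target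

**Totals**

Total step count: 14.
Longest linear sequence: 11 steps (steps 4 to 14, from 5-hexyn-1-ol).

**Steps most likely to fail**

1. Step 11 (proposed new method). The slow 14-membered ring closure may be outrun by intermolecular alkylation (oligomerisation) or by thermal loss of the sultam anion from the enolate, and facial selectivity may erode at the temperature the closure needs. The fallback sets out from ylide 15 and aldehyde 4 and returns at 18, using only known reaction types. Aldehyde 4 would be converted with HC(OMe)3 and catalytic acid into its dimethyl acetal, (2Z)-1-chloro-6,6-dimethoxy-3-methylhex-2-ene F1. The sodium enolate of 15 (NaN(SiMe3)2, THF/HMPA, −78 → 0 °C) would then be alkylated intermolecularly with F1, the established camphorsultam imide alkylation by an allylic halide with the same facial control, to give the (R)-C1-allylated ylide acetal F2. Mild aqueous acid would unmask the aldehyde, the ylide being carried through as its phosphonium salt and released with NaHCO3, to give the (R)-C1-allylated ylide aldehyde F3. Slow addition of F3 to warm CH2Cl2 at high dilution would close the ring at C7=C8 by an intramolecular stabilised Wittig reaction, a known macrocyclisation mode, to deliver 18.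

2. Step 12. The imide-derived hemiaminal may collapse and be reduced further to the primary alcohol, or the hindered enoate may be reduced incompletely. The fallback sets out from 18 and returns at 20 by separating the two reductions. LiBH4 (Et2O, one equivalent of MeOH, 0 °C) would reduce only the activated imide and release the auxiliary, giving methyl (1E,5Z,8R,11E)-8-(hydroxymethyl)-5,11-dimethylcyclotetradeca-1,5,11-triene-1-carboxylate F4. Dess–Martin oxidation would give methyl (1E,5Z,8R,11E)-8-formyl-5,11-dimethylcyclotetradeca-1,5,11-triene-1-carboxylate F5. Ohira–Bestmann alkynylation would give methyl (1E,5Z,8R,11E)-8-ethynyl-5,11-dimethylcyclotetradeca-1,5,11-triene-1-carboxylate F6. Reduction of the ester with i-Bu2AlH (CH2Cl2, −78 °C) would then give 20.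

3. Step 9. C-alkylation of the stabilised ylide by the unactivated homoallylic iodide may be sluggish and lose material to dehydrohalogenation. The fallback sets out from 13 and returns at 16 by changing the olefination type. The sodium salt of trimethyl phosphonoacetate (NaH, DMSO, 50 °C), a far stronger carbon nucleophile that is still less basic than the imide enolate, would be alkylated by 13 to give methyl (5E)-2-(dimethoxyphosphoryl)-6-methyl-10-oxo-10-[(2S)-bornane-10,2-sultam-N-yl]dec-5-enoate F7. A Horner–Wadsworth–Emmons reaction of F7 with 4 under LiCl/i-Pr2NEt in MeCN would give 16, the (E)-isomer being separated from any (Z)-isomer by chromatography.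

Further compounds
F1 | step 11 | (2Z)-1-chloro-6,6-dimethoxy-3-methylhex-2-ene | ClC/C=C(/C)CCC(OC)OC
F2 | step 11 | (R)-C1-allylated ylide acetal (15 carrying the (2Z)-6,6-dimethoxy-3-methylhex-2-en-1-yl group on the imide α-carbon) | COC(=O)C(CC/C=C(\C)CC[C@H](C/C=C(/C)CCC(OC)OC)C(=O)N1[C@H]2C[C@@H]3CC[C@@]2(CS1(=O)=O)C3(C)C)=P(c1ccccc1)(c1ccccc1)c1ccccc1
F3 | step 11 | (R)-C1-allylated ylide aldehyde (F2 with the acetal hydrolysed to the aldehyde) | COC(=O)C(CC/C=C(\C)CC[C@H](C/C=C(/C)CCC=O)C(=O)N1[C@H]2C[C@@H]3CC[C@@]2(CS1(=O)=O)C3(C)C)=P(c1ccccc1)(c1ccccc1)c1ccccc1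
F4 | step 12 | methyl (1E,5Z,8R,11E)-8-(hydroxymethyl)-5,11-dimethylcyclotetradeca-1,5,11-triene-1-carboxylate | OC[C@H]1C/C=C(/C)CC/C=C(/C(=O)OC)CC/C=C(\C)CC1
F5 | step 12 | methyl (1E,5Z,8R,11E)-8-formyl-5,11-dimethylcyclotetradeca-1,5,11-triene-1-carboxylate | O=C[C@H]1C/C=C(/C)CC/C=C(/C(=O)OC)CC/C=C(\C)CC1
F6 | step 12 | methyl (1E,5Z,8R,11E)-8-ethynyl-5,11-dimethylcyclotetradeca-1,5,11-triene-1-carboxylate | C#C[C@H]1C/C=C(/C)CC/C=C(/C(=O)OC)CC/C=C(\C)CC1
F7 | step 9 | methyl (5E)-2-(dimethoxyphosphoryl)-6-methyl-10-oxo-10-[(2S)-bornane-10,2-sultam-N-yl]dec-5-enoate | COC(=O)C(CC/C=C(\C)CCCC(=O)N1[C@H]2C[C@@H]3CC[C@@]2(CS1(=O)=O)C3(C)C)P(=O)(OC)OC
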